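**Retrosynthetic overview**
- The strategy rests on ring carbon C5 of the oxolan-2-one (the only ring): it carries O1 and is allylic to the exocyclic C1′=C2′ bond. The O1–C5 bond is therefore the 1,3-transposed form of a C2′–O bond in a 4,7-dihydrooxepin-2(3H)-one whose ring alkene is C5=C1′.
- The oxepinone comes from ring-closing metathesis (C5=C1′) of the ester of a 2-alkenyl-3-methylhex-4-enoic acid with a 2-methylallylic alcohol. The acid (C3 and C4) comes from an Ireland–Claisen rearrangement with chirality transfer; the alcohol (C2′) comes from prenol by asymmetric epoxidation.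
- After the contraction, C3′=C4′ is made by Julia–Kocienski olefination with a sulfone that carries C5′, C3″=C4″ by Wittig extension, and C5″–C6″ by a reductive syn-aldol with but-3-en-2-one.
- Ring order: the seven-membered lactone is closed first (metathesis) and then contracted to the five-membered lactone; no other ring is formed.

Key step: step 11

Remark: locants C2–C5 are those of the oxolan-2-one, C1′–C5′ the chain on C5 and C1″–C8″ the chain on C3. Compounds 5 and 7 are taken as catalogue compounds.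

**Route**

Step 1
Reactants: 1 3-methylbut-2-en-1-ol (prenol)
Product: 2 [(2S)-3,3-dimethyloxiran-2-yl]methanol
Conditions: Ti(OiPr)4 (5 mol%), L-(+)-diisopropyl tartrate (6 mol%), t-BuOOH, 4 Å sieves, CH2Cl2, −20 °C
Reagents that add atoms: tert-butyl hydroperoxide, CC(C)(C)OO
Why: Sharpless asymmetric epoxidation; the L-(+)-tartrate catalyst should deliver oxygen to the alkene face that gives the (2S)-epoxy alcohol, the sense known for other 3,3-disubstituted primary allylic alcohols.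

Step 2
Reactants: 2 [(2S)-3,3-dimethyloxiran-2-yl]methanol
Product: 3 tert-butyl{[(2S)-3,3-dimethyloxiran-2-yl]methoxy}dimethylsilane
Conditions: t-BuMe2SiCl, imidazole, CH2Cl2, 0 °C
Reagents that add atoms: tert-butyl(chloro)dimethylsilane, CC(C)(C)[Si](C)(C)Cl
Why: Silylation of the primary alcohol under weakly basic conditions, which should not trigger a Payne rearrangement.

Step 3
Reactants: 3 tert-butyl{[(2S)-3,3-dimethyloxiran-2-yl]methoxy}dimethylsilane
Product: 4 (2R)-1-{[tert-butyl(dimethyl)silyl]oxy}-3-methylbut-3-en-2-ol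
Conditions: Al(OiPr)3 (30 mol%), toluene, 110 °C
Reagents that add atoms: none
Why: Aluminium alkoxide-promoted isomerisation of a trisubstituted epoxide to an allylic alcohol: the tertiary C–O bond opens with loss of a methyl proton, the C2–O bond is untouched, and the descriptor changes from S to R only through the CIP ranking.

Step 4
Reactants: 5 (E)-pent-3-en-2-ol (racemic)
Product: 6 (2S,3E)-pent-3-en-2-ol
Conditions: Candida antarctica lipase B (immobilised), vinyl acetate (0.6 equiv), pentane, 25 °C, stopped just past half conversion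
Reagents that add atoms: none
Why: Enzymatic kinetic resolution by acyl transfer; the lipase should acetylate the (R)-alcohol (methyl as the small, propenyl as the large group) and leave the (S)-alcohol.

Step 5
Reactants: 7 1-methoxy-4-[(prop-2-yn-1-yloxy)methyl]benzene (4-methoxybenzyl propargyl ether)
Product: 10 (3E)-5-[(4-methoxybenzyl)oxy]-4-methylpent-3-en-1-ol, via alkenyldimethylalane 8 (not isolated), via lithium alkenylalanate 9 (not isolated)
Conditions: Me3Al (2 equiv), Cp2ZrCl2 (25 mol%), ClCH2CH2Cl, 25 °C; n-BuLi, THF, −78 °C; ethylene oxide, −78 → 0 °C; aq. potassium sodium tartrate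
Reagents that add atoms: trimethylaluminium, C[Al](C)C; ethylene oxide, C1CO1
Why: Negishi zirconium-catalysed carboalumination adds methyl and aluminium syn across the alkyne with aluminium on the terminal carbon, and the derived alanate opens the oxirane with retention, which fixes the (E)-trisubstituted alkene.

Step 6
Reactants: 10 (3E)-5-[(4-methoxybenzyl)oxy]-4-methylpent-3-en-1-ol
Product: 11 (3E)-5-[(4-methoxybenzyl)oxy]-4-methylpent-3-enoic acid
Conditions: TEMPO (20 mol%), PhI(OAc)2 (2.4 equiv), MeCN–H2O 1:1, 25 °C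
Reagents that add atoms: water, O
Why: Oxoammonium-mediated oxidation of the primary alcohol through the aldehyde hydrate to the acid, under conditions that should leave the PMB ether and the β,γ-alkene in place.

Step 7
Reactants: 11 (3E)-5-[(4-methoxybenzyl)oxy]-4-methylpent-3-enoic acid; 6 (2S,3E)-pent-3-en-2-ol
Product: 12 (2S,3E)-pent-3-en-2-yl (3E)-5-[(4-methoxybenzyl)oxy]-4-methylpent-3-enoate
Conditions: DCC, DMAP (5 mol%), CH2Cl2, 0 °C
Reagents that add atoms: none
Why: Steglich esterification with retention at the carbinol carbon; the low temperature and small amount of DMAP should keep the alkene out of conjugation.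

Step 8
Reactants: 12 (2S,3E)-pent-3-en-2-yl (3E)-5-[(4-methoxybenzyl)oxy]-4-methylpent-3-enoate
Product: 16 (2R,3R,4E)-2-{(1E)-3-[(4-methoxybenzyl)oxy]-2-methylprop-1-en-1-yl}-3-methylhex-4-enoic acid, via lithium dienolate 13 (not isolated), via silyl ketene acetal 14 (not isolated), via trimethylsilyl ester 15 (not isolated)
Conditions: LiN(iPr)2, THF–DMPU 4:1, −78 °C; Me3SiCl, −78 → 25 °C; 1 M HCl
Reagents that add atoms: none
Why: Ireland–Claisen rearrangement: deprotonation in THF–DMPU should give the Z(O)-dienolate, and the chair transition state with the carbinol methyl equatorial and the (E)-alkene transfers the (S) carbinol chirality to the 2,3-syn (2R,3R) pair (later C3 and C4) and a new (E)-propenyl group.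

Step 9
Reactants: 16 (2R,3R,4E)-2-{(1E)-3-[(4-methoxybenzyl)oxy]-2-methylprop-1-en-1-yl}-3-methylhex-4-enoic acid; 4 (2R)-1-{[tert-butyl(dimethyl)silyl]oxy}-3-methylbut-3-en-2-ol
Product: 17 (2R)-1-{[tert-butyl(dimethyl)silyl]oxy}-3-methylbut-3-en-2-yl (2R,3R,4E)-2-{(1E)-3-[(4-methoxybenzyl)oxy]-2-methylprop-1-en-1-yl}-3-methylhex-4-enoate
Conditions: DCC, DMAP (20 mol%), CH2Cl2, −20 → 0 °C
Reagents that add atoms: none
Why: Steglich esterification with retention at the carbinol carbon (later C2′); the low temperature should limit epimerisation of the α-alkenyl centre.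

Step 10
Reactants: 17 (2R)-1-{[tert-butyl(dimethyl)silyl]oxy}-3-methylbut-3-en-2-yl (2R,3R,4E)-2-{(1E)-3-[(4-methoxybenzyl)oxy]-2-methylprop-1-en-1-yl}-3-methylhex-4-enoate
Product: 18 (3R,4R,7R)-7-({[tert-butyl(dimethyl)silyl]oxy}methyl)-3-{(1E)-3-[(4-methoxybenzyl)oxy]-2-methylprop-1-en-1-yl}-4,6-dimethyl-4,7-dihydrooxepin-2(3H)-one
Conditions: second-generation Grubbs catalyst RuCl2(=CHPh)(PCy3)(H2IMes) (10 mol%), CH2Cl2 (2 mM), 40 °C
Reagents that add atoms: none
Why: Ring-closing metathesis: the ruthenium alkylidene should form at the propenyl group and close onto the isopropenyl group with loss of propene, while the hindered trisubstituted side-chain alkene stays out.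

Step 11
Reactants: 18 (3R,4R,7R)-7-({[tert-butyl(dimethyl)silyl]oxy}methyl)-3-{(1E)-3-[(4-methoxybenzyl)oxy]-2-methylprop-1-en-1-yl}-4,6-dimethyl-4,7-dihydrooxepin-2(3H)-one
Product: 19 (3S,4S,5S)-5-[(2E)-4-{[tert-butyl(dimethyl)silyl]oxy}but-2-en-2-yl]-3-{(1E)-3-[(4-methoxybenzyl)oxy]-2-methylprop-1-en-1-yl}-4-methyloxolan-2-one
Conditions: Pd(PPh3)4 (5 mol%, zerovalent palladium), THF, 50 °C
Reagents that add atoms: none
Why: Pd(PPh3)4 adds oxidatively to the allylic C2′–O1 bond of 18 anti to the leaving carboxylate and gives a zwitterionic π-allylpalladium carboxylate over C5–C1′–C2′; the tethered carboxylate then attacks the allyl terminus C5 anti to palladium, which forms the O1–C5 bond, closes the oxolan-2-one by a 5-exo attack and leaves the exocyclic C1′=C2′ alkene. The closest known reaction type is the zerovalent-palladium 1,3-transposition of allylic carboxylates and the ionisation and reclosure of vinyl lactones, here run in the ring-contracting direction. The new stereocentre C5 is set by net retention (two inversions): the oxygen returns to the allyl face from which it left the (R)-configured C2′, and with the CH2OTBS group syn on the allyl this face gives (5S), trans to the C4 methyl group. The (E)-alkene follows because ring carbon C4 is held anti on the allyl, so the C2′ substituent has to sit syn. The step needs attack at C5 in preference to return at C2′ and no β-hydride loss to a dienoic acid; the lower strain of the five-membered lactone makes C5 closure the sink of a reversible ionisation, and the base-free medium at moderate temperature should disfavour elimination. The allylic silyl and PMB ethers are not ionised by zerovalent palladium.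

Step 12
Reactants: 19 (3S,4S,5S)-5-[(2E)-4-{[tert-butyl(dimethyl)silyl]oxy}but-2-en-2-yl]-3-{(1E)-3-[(4-methoxybenzyl)oxy]-2-methylprop-1-en-1-yl}-4-methyloxolan-2-one
Product: 20 (3S,4S,5S)-5-[(2E)-4-hydroxybut-2-en-2-yl]-3-{(1E)-3-[(4-methoxybenzyl)oxy]-2-methylprop-1-en-1-yl}-4-methyloxolan-2-one
Conditions: HF·pyridine, pyridine, THF, 0 → 25 °C
Reagents that add atoms: none
Why: Buffered fluoride cleavage of the primary allylic silyl ether; the PMB ether, the lactone and its acidic C3–H should not be affected under these near-neutral conditions.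

Step 13
Reactants: 20 (3S,4S,5S)-5-[(2E)-4-hydroxybut-2-en-2-yl]-3-{(1E)-3-[(4-methoxybenzyl)oxy]-2-methylprop-1-en-1-yl}-4-methyloxolan-2-one
Product: 21 (3S,4S,5S)-3-{(1E)-3-[(4-methoxybenzyl)oxy]-2-methylprop-1-en-1-yl}-4-methyl-5-[(2E)-4-oxobut-2-en-2-yl]oxolan-2-one
Conditions: MnO2 (activated, excess), CH2Cl2, 25 °C
Reagents that add atoms: none
Why: Neutral heterogeneous oxidation of an allylic alcohol to the (E)-enal.

Step 14
Reactants: 22 (4R)-4-benzyl-1,3-oxazolidin-2-one; 23 hexanoyl chloride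
Product: 25 (4R)-4-benzyl-3-hexanoyl-1,3-oxazolidin-2-one, via lithium oxazolidinide 24 (not isolated)
Conditions: n-BuLi, THF, −78 °C; 23, −78 → 0 °C
Reagents that add atoms: none
Why: N-Acylation of the lithiated auxiliary by the acid chloride.

Step 15
Reactants: 25 (4R)-4-benzyl-3-hexanoyl-1,3-oxazolidin-2-one
Product: 27 (4R)-4-benzyl-3-[(2S)-2-(hydroxymethyl)hexanoyl]-1,3-oxazolidin-2-one, via chlorotitanium enolate 26 (not isolated)
Conditions: TiCl4, iPr2NEt, CH2Cl2, 0 °C; 1,3,5-trioxane, TiCl4, 0 °C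
Reagents that add atoms: 1,3,5-trioxane, C1OCOCO1
Why: Auxiliary-controlled hydroxymethylation (Evans titanium enolate alkylation): the (Z)-enolate is attacked by TiCl4-activated trioxane on the face away from the benzyl group, which sets the (2S) centre (later C5′).

Step 16
Reactants: 27 (4R)-4-benzyl-3-[(2S)-2-(hydroxymethyl)hexanoyl]-1,3-oxazolidin-2-one
Product: 28 (4R)-4-benzyl-3-[(2S)-2-({[tert-butyl(dimethyl)silyl]oxy}methyl)hexanoyl]-1,3-oxazolidin-2-one
Conditions: t-BuMe2SiCl, imidazole, DMF, 25 °C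
Reagents that add atoms: tert-butyl(chloro)dimethylsilane, CC(C)(C)[Si](C)(C)Cl
Why: Silylation of the primary alcohol under conditions too mild for retro-aldol cleavage or dehydration.

Step 17
Reactants: 28 (4R)-4-benzyl-3-[(2S)-2-({[tert-butyl(dimethyl)silyl]oxy}methyl)hexanoyl]-1,3-oxazolidin-2-one
Product: 29 (2R)-2-({[tert-butyl(dimethyl)silyl]oxy}methyl)hexan-1-ol
Conditions: LiBH4, MeOH (1 equiv), Et2O, 0 °C
Reagents that add atoms: none
Why: Reductive removal of the auxiliary by hydride attack on the exocyclic imide carbonyl; the stereocentre is not touched and 1,3-silyl migration should not occur at 0 °C.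

Step 18
Reactants: 29 (2R)-2-({[tert-butyl(dimethyl)silyl]oxy}methyl)hexan-1-ol
Product: 30 5-{[(2S)-2-({[tert-butyl(dimethyl)silyl]oxy}methyl)hexyl]sulfanyl}-1-phenyl-1H-tetrazole
Conditions: 1-phenyl-1H-tetrazole-5-thiol, PPh3, DIAD, THF, 0 → 25 °C
Reagents that add atoms: 1-phenyl-1H-tetrazole-5-thiol, Sc1nnnn1-c1ccccc1
Why: Mitsunobu thioetherification at the primary carbon; the adjacent stereocentre is not involved.

Step 19
Reactants: 30 5-{[(2S)-2-({[tert-butyl(dimethyl)silyl]oxy}methyl)hexyl]sulfanyl}-1-phenyl-1H-tetrazole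
Product: 31 5-{[(2S)-2-({[tert-butyl(dimethyl)silyl]oxy}methyl)hexyl]sulfonyl}-1-phenyl-1H-tetrazole
Conditions: (NH4)6Mo7O24·4H2O (10 mol%), 30% H2O2, EtOH, 0 → 25 °C
Reagents that add atoms: hydrogen peroxide, OO
Why: Molybdate-catalysed oxidation of the sulfide to the sulfone, the usual entry to phenyltetrazolyl sulfones.

Step 20
Reactants: 31 5-{[(2S)-2-({[tert-butyl(dimethyl)silyl]oxy}methyl)hexyl]sulfonyl}-1-phenyl-1H-tetrazole; 21 (3S,4S,5S)-3-{(1E)-3-[(4-methoxybenzyl)oxy]-2-methylprop-1-en-1-yl}-4-methyl-5-[(2E)-4-oxobut-2-en-2-yl]oxolan-2-one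
Product: 33 (3S,4S,5S)-5-[(2E,4E,6R)-6-({[tert-butyl(dimethyl)silyl]oxy}methyl)deca-2,4-dien-2-yl]-3-{(1E)-3-[(4-methoxybenzyl)oxy]-2-methylprop-1-en-1-yl}-4-methyloxolan-2-one, via potassium sulfonyl carbanion 32 (not isolated)
Conditions: KN(SiMe3)2, DME, −60 °C; 21, −60 → 25 °C; aq. NH4Cl
Reagents that add atoms: none
Why: Julia–Kocienski olefination: 1,2-addition of the pre-metalated sulfone to the enal, Smiles rearrangement and loss of SO2 and tetrazolate should give the (E)-C3′=C4′ bond; pre-metalation keeps free base away from the lactone.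

Step 21
Reactants: 33 (3S,4S,5S)-5-[(2E,4E,6R)-6-({[tert-butyl(dimethyl)silyl]oxy}methyl)deca-2,4-dien-2-yl]-3-{(1E)-3-[(4-methoxybenzyl)oxy]-2-methylprop-1-en-1-yl}-4-methyloxolan-2-one
Product: 34 (3S,4S,5S)-5-[(2E,4E,6R)-6-({[tert-butyl(dimethyl)silyl]oxy}methyl)deca-2,4-dien-2-yl]-3-[(1E)-3-hydroxy-2-methylprop-1-en-1-yl]-4-methyloxolan-2-one
Conditions: DDQ, CH2Cl2–pH 7 phosphate buffer 10:1, 0 °C
Reagents that add atoms: none
Why: Oxidative cleavage of the PMB ether by DDQ; the diene carries an inward methyl group in its s-cis form and should therefore not undergo cycloaddition, and the buffer protects the silyl ether.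

Step 22
Reactants: 34 (3S,4S,5S)-5-[(2E,4E,6R)-6-({[tert-butyl(dimethyl)silyl]oxy}methyl)deca-2,4-dien-2-yl]-3-[(1E)-3-hydroxy-2-methylprop-1-en-1-yl]-4-methyloxolan-2-one
Product: 35 (3S,4S,5S)-5-[(2E,4E,6R)-6-({[tert-butyl(dimethyl)silyl]oxy}methyl)deca-2,4-dien-2-yl]-4-methyl-3-[(1E)-2-methyl-3-oxoprop-1-en-1-yl]oxolan-2-one
Conditions: MnO2 (activated, excess), CH2Cl2, 25 °C
Reagents that add atoms: none
Why: Neutral allylic oxidation to the enal, which avoids base at the now more acidic C3–H.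

Step 23
Reactants: 35 (3S,4S,5S)-5-[(2E,4E,6R)-6-({[tert-butyl(dimethyl)silyl]oxy}methyl)deca-2,4-dien-2-yl]-4-methyl-3-[(1E)-2-methyl-3-oxoprop-1-en-1-yl]oxolan-2-one
Product: 36 (3S,4S,5S)-5-[(2E,4E,6R)-6-({[tert-butyl(dimethyl)silyl]oxy}methyl)deca-2,4-dien-2-yl]-4-methyl-3-[(1E,3E)-2-methyl-5-oxopenta-1,3-dien-1-yl]oxolan-2-one
Conditions: Ph3P=CHCHO (1.3 equiv), toluene, 70 °C
Reagents that add atoms: (triphenyl-λ5-phosphanylidene)acetaldehyde, O=CC=P(c1ccccc1)(c1ccccc1)c1ccccc1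
Why: Wittig reaction with a stabilised, weakly basic ylide, which should give the (E)-C3″=C4″ bond; the less electrophilic dienal product should not be homologated again.

Step 24
Reactants: 36 (3S,4S,5S)-5-[(2E,4E,6R)-6-({[tert-butyl(dimethyl)silyl]oxy}methyl)deca-2,4-dien-2-yl]-4-methyl-3-[(1E,3E)-2-methyl-5-oxopenta-1,3-dien-1-yl]oxolan-2-one; 37 but-3-en-2-one
Product: 40 (3S,4S,5S)-5-[(2E,4E,6R)-6-({[tert-butyl(dimethyl)silyl]oxy}methyl)deca-2,4-dien-2-yl]-3-[(1E,3E,5S,6R)-5-hydroxy-2,6-dimethyl-7-oxoocta-1,3-dien-1-yl]-4-methyloxolan-2-one, via enolborinate 38 (not isolated), via boron aldolate 39 (not isolated)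
Conditions: (+)-Ipc2BH [(+)-diisopinocampheylborane, from (−)-α-pinene, 1.3 equiv], 37 (1.5 equiv), Et2O, 0 °C; 36, −78 → −20 °C; pH 7 buffer, MeOH, 30% H2O2, 0 °C
Reagents that add atoms: none
Why: Reductive aldol reaction: 1,4-hydroboration of the s-cis enone gives the (Z)-enolborinate regiospecifically at C6″, which adds through a closed chair transition state to give the 5″,6″-syn pair; the isopinocampheyl groups from (−)-α-pinene are expected to direct it to the Re face of the aldehyde, as the corresponding allylboranes do, which corresponds to (5″S,6″R), and the amine-free medium spares the acidic C3–H.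

Step 25
Reactants: 40 (3S,4S,5S)-5-[(2E,4E,6R)-6-({[tert-butyl(dimethyl)silyl]oxy}methyl)deca-2,4-dien-2-yl]-3-[(1E,3E,5S,6R)-5-hydroxy-2,6-dimethyl-7-oxoocta-1,3-dien-1-yl]-4-methyloxolan-2-one
Product: 41 (3S,4S,5S)-5-[(2E,4E,6R)-6-(hydroxymethyl)deca-2,4-dien-2-yl]-3-[(1E,3E,5S,6R)-5-hydroxy-2,6-dimethyl-7-oxoocta-1,3-dien-1-yl]-4-methyloxolan-2-one (CNP0187795.2)
Conditions: HF·pyridine, pyridine, THF, 0 °C
Reagents that add atoms: none
Why: Buffered fluoride cleavage of the primary silyl ether, mild enough that the β-hydroxy ketone, the dienyl carbinol and the lactone should survive.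

**Compound list**
1 | 3-methylbut-2-en-1-ol (prenol) | CC(C)=CCO | starting material
2 | [(2S)-3,3-dimethyloxiran-2-yl]methanol | OC[C@@H]1OC1(C)C | intermediate
3 | tert-butyl{[(2S)-3,3-dimethyloxiran-2-yl]methoxy}dimethylsilane | CC(C)(C)[Si](C)(C)OC[C@@H]1OC1(C)C | intermediate
4 | (2R)-1-{[tert-butyl(dimethyl)silyl]oxy}-3-methylbut-3-en-2-ol | CC(C)(C)[Si](C)(C)OC[C@H](O)C(C)=C | intermediate
5 | (E)-pent-3-en-2-ol, racemic | C/C=C/C(C)O | starting material
6 | (2S,3E)-pent-3-en-2-ol | C[C@H](O)/C=C/C | intermediate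
7 | 1-methoxy-4-[(prop-2-yn-1-yloxy)methyl]benzene | C#CCOCc1ccc(OC)cc1 | starting material
8 | dimethyl{(1E)-3-[(4-methoxybenzyl)oxy]-2-methylprop-1-en-1-yl}alumane | C[Al](C)/C=C(\C)COCc1ccc(OC)cc1 | intermediate
9 | lithium butyl(dimethyl){(1E)-3-[(4-methoxybenzyl)oxy]-2-methylprop-1-en-1-yl}aluminate | [Li+].CCCC[Al-](C)(C)/C=C(\C)COCc1ccc(OC)cc1 | intermediate
10 | (3E)-5-[(4-methoxybenzyl)oxy]-4-methylpent-3-en-1-ol | OCC/C=C(C)/COCc1ccc(OC)cc1 | intermediate
11 | (3E)-5-[(4-methoxybenzyl)oxy]-4-methylpent-3-enoic acid | OC(=O)C/C=C(C)/COCc1ccc(OC)cc1 | intermediate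
12 | (2S,3E)-pent-3-en-2-yl (3E)-5-[(4-methoxybenzyl)oxy]-4-methylpent-3-enoate | C/C=C/[C@H](C)OC(=O)C/C=C(C)/COCc1ccc(OC)cc1 | intermediate
13 | lithium (1Z,3E)-dienolate of 12 (O–Li cis to C3) | [Li+].[O-]/C(O[C@@H](C)/C=C/C)=C\C=C(C)\COCc1ccc(OC)cc1 | intermediate
14 | (1Z,3E)-trimethylsilyl ketene acetal of 12 | C[Si](C)(C)O/C(O[C@@H](C)/C=C/C)=C\C=C(C)\COCc1ccc(OC)cc1 | intermediate
15 | trimethylsilyl ester of 16 | C[Si](C)(C)OC(=O)[C@@H](/C=C(C)/COCc1ccc(OC)cc1)[C@H](C)/C=C/C | intermediate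
16 | (2R,3R,4E)-2-{(1E)-3-[(4-methoxybenzyl)oxy]-2-methylprop-1-en-1-yl}-3-methylhex-4-enoic acid | OC(=O)[C@@H](/C=C(C)/COCc1ccc(OC)cc1)[C@H](C)/C=C/C | intermediate
17 | (2R)-1-{[tert-butyl(dimethyl)silyl]oxy}-3-methylbut-3-en-2-yl ester of 16 | CC(C)(C)[Si](C)(C)OC[C@@H](C(C)=C)OC(=O)[C@@H](/C=C(C)/COCc1ccc(OC)cc1)[C@H](C)/C=C/C | intermediate
18 | (3R,4R,7R)-7-({[tert-butyl(dimethyl)silyl]oxy}methyl)-3-{(1E)-3-[(4-methoxybenzyl)oxy]-2-methylprop-1-en-1-yl}-4,6-dimethyl-4,7-dihydrooxepin-2(3H)-one | O=C1O[C@@H](CO[Si](C)(C)C(C)(C)C)C(C)=C[C@@H](C)[C@@H]1/C=C(C)/COCc2ccc(OC)cc2 | intermediate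
19 | (3S,4S,5S)-5-[(2E)-4-{[tert-butyl(dimethyl)silyl]oxy}but-2-en-2-yl]-3-{(1E)-3-[(4-methoxybenzyl)oxy]-2-methylprop-1-en-1-yl}-4-methyloxolan-2-one | CC(C)(C)[Si](C)(C)OC/C=C(\C)[C@H]1OC(=O)[C@@H](/C=C(C)/COCc2ccc(OC)cc2)[C@@H]1C | intermediate
20 | (3S,4S,5S)-5-[(2E)-4-hydroxybut-2-en-2-yl]-3-{(1E)-3-[(4-methoxybenzyl)oxy]-2-methylprop-1-en-1-yl}-4-methyloxolan-2-one | OC/C=C(\C)[C@H]1OC(=O)[C@@H](/C=C(C)/COCc2ccc(OC)cc2)[C@@H]1C | intermediate
21 | (3S,4S,5S)-3-{(1E)-3-[(4-methoxybenzyl)oxy]-2-methylprop-1-en-1-yl}-4-methyl-5-[(2E)-4-oxobut-2-en-2-yl]oxolan-2-one | O=C/C=C(\C)[C@H]1OC(=O)[C@@H](/C=C(C)/COCc2ccc(OC)cc2)[C@@H]1C | intermediate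
22 | (4R)-4-benzyl-1,3-oxazolidin-2-one | O=C1OC[C@@H](Cc2ccccc2)N1 | starting material
23 | hexanoyl chloride | CCCCCC(Cl)=O | starting material
24 | lithium salt of 22 | [Li+].O=C1OC[C@@H](Cc2ccccc2)[N-]1 | intermediate
25 | (4R)-4-benzyl-3-hexanoyl-1,3-oxazolidin-2-one | CCCCCC(=O)N1[C@H](Cc2ccccc2)COC1=O | intermediate
26 | trichlorotitanium (Z)-enolate of 25 | CCCC/C=C(\O[Ti](Cl)(Cl)Cl)N1[C@H](Cc2ccccc2)COC1=O | intermediate
27 | (4R)-4-benzyl-3-[(2S)-2-(hydroxymethyl)hexanoyl]-1,3-oxazolidin-2-one | CCCC[C@@H](CO)C(=O)N1[C@H](Cc2ccccc2)COC1=O | intermediate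
28 | (4R)-4-benzyl-3-[(2S)-2-({[tert-butyl(dimethyl)silyl]oxy}methyl)hexanoyl]-1,3-oxazolidin-2-one | CCCC[C@@H](CO[Si](C)(C)C(C)(C)C)C(=O)N1[C@H](Cc2ccccc2)COC1=O | intermediate
29 | (2R)-2-({[tert-butyl(dimethyl)silyl]oxy}methyl)hexan-1-ol | CCCC[C@H](CO)CO[Si](C)(C)C(C)(C)C | intermediate
30 | 5-{[(2S)-2-({[tert-butyl(dimethyl)silyl]oxy}methyl)hexyl]sulfanyl}-1-phenyl-1H-tetrazole | CCCC[C@H](CSc1nnnn1-c1ccccc1)CO[Si](C)(C)C(C)(C)C | intermediate
31 | 5-{[(2S)-2-({[tert-butyl(dimethyl)silyl]oxy}methyl)hexyl]sulfonyl}-1-phenyl-1H-tetrazole | CCCC[C@H](CS(=O)(=O)c1nnnn1-c1ccccc1)CO[Si](C)(C)C(C)(C)C | intermediate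
32 | potassium salt of 31 (carbanion at the CH2 next to sulfur) | [K+].CCCC[C@H]([CH-]S(=O)(=O)c1nnnn1-c1ccccc1)CO[Si](C)(C)C(C)(C)C | intermediate
33 | (3S,4S,5S)-5-[(2E,4E,6R)-6-({[tert-butyl(dimethyl)silyl]oxy}methyl)deca-2,4-dien-2-yl]-3-{(1E)-3-[(4-methoxybenzyl)oxy]-2-methylprop-1-en-1-yl}-4-methyloxolan-2-one | CCCC[C@H](/C=C/C=C(\C)[C@H]1OC(=O)[C@@H](/C=C(C)/COCc2ccc(OC)cc2)[C@@H]1C)CO[Si](C)(C)C(C)(C)C | intermediate
34 | (3S,4S,5S)-5-[(2E,4E,6R)-6-({[tert-butyl(dimethyl)silyl]oxy}methyl)deca-2,4-dien-2-yl]-3-[(1E)-3-hydroxy-2-methylprop-1-en-1-yl]-4-methyloxolan-2-one | CCCC[C@H](/C=C/C=C(\C)[C@H]1OC(=O)[C@@H](/C=C(C)/CO)[C@@H]1C)CO[Si](C)(C)C(C)(C)C | intermediate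
35 | (3S,4S,5S)-5-[(2E,4E,6R)-6-({[tert-butyl(dimethyl)silyl]oxy}methyl)deca-2,4-dien-2-yl]-4-methyl-3-[(1E)-2-methyl-3-oxoprop-1-en-1-yl]oxolan-2-one | CCCC[C@H](/C=C/C=C(\C)[C@H]1OC(=O)[C@@H](/C=C(C)/C=O)[C@@H]1C)CO[Si](C)(C)C(C)(C)C | intermediate
36 | (3S,4S,5S)-5-[(2E,4E,6R)-6-({[tert-butyl(dimethyl)silyl]oxy}methyl)deca-2,4-dien-2-yl]-4-methyl-3-[(1E,3E)-2-methyl-5-oxopenta-1,3-dien-1-yl]oxolan-2-one | CCCC[C@H](/C=C/C=C(\C)[C@H]1OC(=O)[C@@H](/C=C(C)/C=C/C=O)[C@@H]1C)CO[Si](C)(C)C(C)(C)C | intermediate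
37 | but-3-en-2-one (methyl vinyl ketone) | CC(=O)C=C | starting material
38 | (Z)-but-2-en-2-yl bis(isopinocampheyl)borinate, from (+)-Ipc2BH and 37 | C/C=C(/C)OB([C@H]1C[C@H]2C[C@@H]([C@@H]1C)C2(C)C)[C@H]1C[C@H]2C[C@@H]([C@@H]1C)C2(C)C | intermediate
39 | C5″-O-bis(isopinocampheyl)boryl aldolate of 40 | CCCC[C@H](/C=C/C=C(\C)[C@H]1OC(=O)[C@@H](/C=C(C)/C=C/[C@H](OB([C@H]2C[C@H]3C[C@@H]([C@@H]2C)C3(C)C)[C@H]2C[C@H]3C[C@@H]([C@@H]2C)C3(C)C)[C@@H](C)C(C)=O)[C@@H]1C)CO[Si](C)(C)C(C)(C)C | intermediate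
40 | (3S,4S,5S)-5-[(2E,4E,6R)-6-({[tert-butyl(dimethyl)silyl]oxy}methyl)deca-2,4-dien-2-yl]-3-[(1E,3E,5S,6R)-5-hydroxy-2,6-dimethyl-7-oxoocta-1,3-dien-1-yl]-4-methyloxolan-2-one | CCCC[C@H](/C=C/C=C(\C)[C@H]1OC(=O)[C@@H](/C=C(C)/C=C/[C@H](O)[C@@H](C)C(C)=O)[C@@H]1C)CO[Si](C)(C)C(C)(C)C | intermediate
41 | (3S,4S,5S)-5-[(2E,4E,6R)-6-(hydroxymethyl)deca-2,4-dien-2-yl]-3-[(1E,3E,5S,6R)-5-hydroxy-2,6-dimethyl-7-oxoocta-1,3-dien-1-yl]-4-methyloxolan-2-one (CNP0187795.2) | CCCC[C@H](/C=C/C=C(\C)[C@H]1OC(=O)[C@@H](/C=C(C)/C=C/[C@H](O)[C@@H](C)C(C)=O)[C@@H]1C)CO | target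

**Step count**
Total: 25 steps. Longest linear sequence: 15 steps (from 7 through steps 5–13 and 20–25 to 41).

**Steps most likely to fail**

Step 11. The π-allyl intermediate may lose a β-hydride to give a dienoic acid, or the carboxylate may return without facial control after π–σ–π exchange. The fallback moves the oxygen without a π-allylmetal. It sets out from 18: LiOH in THF–water at 0 °C would open the lactone to the (Z)-allylic hydroxy acid F1. Ph3SiOReO3 (5 mol%) in Et2O would then shift the hydroxyl from C6 to C4 of the heptenoic acid by a [3,3]-rearrangement of the perrhenate ester. The γ-hydroxy acid so formed closes to the lactone, which should draw the reversible transposition towards the trans,trans isomer, and the route is rejoined at 19.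

Step 8. Deprotonation may give the dienolate without geometric control, or mainly as the E(O) isomer, so that the 2,3-anti acid accompanies 16. The fallback inverts the pairing of alkene and enolate geometry and sets out from 11. Commercial (R)-but-3-yn-2-ol would be C-methylated through its dianion (n-BuLi, then MeI) to (2R)-pent-3-yn-2-ol F2 and esterified with 11 (DCC, DMAP) to the alkynyl ester F3. Semi-hydrogenation (H2, Pd/CaCO3 poisoned with Pb(OAc)2, quinoline) would give the (2R,3Z)-pent-3-en-2-yl ester F4. LiN(iPr)2 in THF without DMPU, then Me3SiCl, should give the kinetically preferred E(O)-ketene acetal. Its chair transition state, with the (Z)-methyl axial and the carbinol methyl held equatorial by A(1,3) strain, leads to the same acid, and the route is rejoined at 16.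

Step 24. The chiral enolborinate may discriminate poorly between the faces of the conjugated dienal, or residual borane may reduce it. The fallback sets the syn pair with an auxiliary and sets out from 36. The dibutylboron (Z)-enolate of commercial (4R)-4-benzyl-3-propanoyl-1,3-oxazolidin-2-one (Bu2BOTf, iPr2NEt, CH2Cl2, −78 → 0 °C) would give the syn-aldol imide F5 with the (5″S,6″R) configuration. Me3Al and MeNH(OMe)·HCl in THF at −20 °C, assisted by the free C5″ hydroxyl, would exchange the auxiliary for the N-methoxy-N-methylamide F6. MeMgBr in THF at −40 °C would then give the methyl ketone, and the route is rejoined at 40.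

**Further compounds**
F1 | step 11 | (2R,3R,4Z,6R)-7-{[tert-butyl(dimethyl)silyl]oxy}-6-hydroxy-2-{(1E)-3-[(4-methoxybenzyl)oxy]-2-methylprop-1-en-1-yl}-3,5-dimethylhept-4-enoic acid | OC(=O)[C@@H](/C=C(C)/COCc1ccc(OC)cc1)[C@H](C)/C=C(C)\[C@@H](O)CO[Si](C)(C)C(C)(C)C
F2 | step 8 | (2R)-pent-3-yn-2-ol | C[C@@H](O)C#CC
F3 | step 8 | (2R)-pent-3-yn-2-yl (3E)-5-[(4-methoxybenzyl)oxy]-4-methylpent-3-enoate | CC#C[C@@H](C)OC(=O)C/C=C(C)/COCc1ccc(OC)cc1
F4 | step 8 | (2R,3Z)-pent-3-en-2-yl (3E)-5-[(4-methoxybenzyl)oxy]-4-methylpent-3-enoate | C/C=C\[C@@H](C)OC(=O)C/C=C(C)/COCc1ccc(OC)cc1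
F5 | step 24 | (4R)-4-benzyl-3-[(2R,3S)-3-hydroxy-2-methylpropanoyl]-1,3-oxazolidin-2-one carrying at C3 of the acyl chain the (1E,3E)-dienyl lactone residue of 36 | CCCC[C@H](/C=C/C=C(\C)[C@H]1OC(=O)[C@@H](/C=C(C)/C=C/[C@H](O)[C@@H](C)C(=O)N2[C@H](Cc3ccccc3)COC2=O)[C@@H]1C)CO[Si](C)(C)C(C)(C)C
F6 | step 24 | N-methoxy-N-methylamide corresponding to F5 | CCCC[C@H](/C=C/C=C(\C)[C@H]1OC(=O)[C@@H](/C=C(C)/C=C/[C@H](O)[C@@H](C)C(=O)N(C)OC)[C@@H]1C)CO[Si](C)(C)C(C)(C)C
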